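**Retrosynthetic overview**
- The target is the acyclic anti-1,3-diol (3S,5S)-1-(4-hydroxy-3-methoxyphenyl)tetradecane-3,5-diol. No ring is formed in the route; the only ring, the guaiacol arene, is bought.
- Both carbinol centres come from one double asymmetric hydrogenation of an achiral 1,3-diketone, using a BINAP complex of divalent ruthenium.
- The 1,3-diketone comes from forming the C4–C5 bond by crossed Claisen condensation of zingerone (1), through its kinetic methyl-side enolate, with methyl decanoate (2).

Assumption: zingerone, methyl decanoate, LiN(i-Pr)2 solution and RuCl2[(S)-BINAP] are taken as commercial; because the route has only two steps, the risk ranking at the end covers both of them instead of three.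

**Route**

Step 1
Reactants: 1 zingerone [4-(4-hydroxy-3-methoxyphenyl)butan-2-one]; 2 methyl decanoate
Product: 5 [10]-gingerdione = 1-(4-hydroxy-3-methoxyphenyl)tetradecane-3,5-dione (achiral; mostly enol form), via dilithium phenoxide-enolate of zingerone 3 (not isolated), via dilithium salt of [10]-gingerdione 4 (not isolated)
Conditions: 1 (2.1 equiv), LiN(i-Pr)2 (4.3 equiv), THF, −78 °C, 1 h; then 2 (1.0 equiv), −78 °C → 20 °C, 12 h; 1 M HCl to pH 3
Reagents that add atoms: none
Why: Crossed Claisen condensation: lithium diisopropylamide at −78 °C deprotonates the phenol and then the methyl group (kinetic enolate 3), which is C-acylated by the methyl ester; the phenoxide cannot be acylated productively by a methyl ester, the product is trapped as the stabilised diketonate 4 (excess 3 acts as base and returns as recoverable 1), and no stereocenter is created.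

Step 2
Reactants: 5 [10]-gingerdione
Product: 8 (3S,5S)-1-(4-hydroxy-3-methoxyphenyl)tetradecane-3,5-diol (anti diol, the target), via (S)-[10]-gingerol 6 (not isolated), via (3S)-3-hydroxy-5-oxo regioisomer 7 (not isolated)
Conditions: RuCl2[(S)-BINAP] (1 mol%), H2 (80 atm), MeOH, 50 °C, 48 h; chromatography, then recrystallisation
Reagents that add atoms: none
Why: Noyori asymmetric hydrogenation of a 1,3-diketone with a BINAP complex of divalent ruthenium: (S)-BINAP delivers hydrogen to each chelated carbonyl in the sense that gives (S)-3-hydroxy esters from 3-oxo esters, so the first reduction gives the (S)-hydroxy ketones 6 and 7 and the second, catalyst-controlled reduction gives the anti (3S,5S)-diol (as (R)-BINAP gives (R,R)-pentane-2,4-diol from acetylacetone), with minor-enantiomer material ending up mainly in the separable syn diol; both H2 molecules end up entirely in the product and the phenol, aryl ether and arene are untouched.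

**Compound list**
1 | zingerone, 4-(4-hydroxy-3-methoxyphenyl)butan-2-one | CC(=O)CCc1ccc(O)c(OC)c1 | starting material
2 | methyl decanoate | CCCCCCCCCC(=O)OC | starting material
3 | dilithium phenoxide-enolate of zingerone (kinetic, methyl side) | [Li+].[Li+].C=C([O-])CCc1ccc([O-])c(OC)c1 | intermediate
4 | dilithium salt of [10]-gingerdione (phenoxide plus diketonate) | [Li+].[Li+].CCCCCCCCCC(=O)C=C([O-])CCc1ccc([O-])c(OC)c1 | intermediate
5 | [10]-gingerdione, 1-(4-hydroxy-3-methoxyphenyl)tetradecane-3,5-dione | CCCCCCCCCC(=O)CC(=O)CCc1ccc(O)c(OC)c1 | intermediate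
6 | (S)-[10]-gingerol, (5S)-5-hydroxy-1-(4-hydroxy-3-methoxyphenyl)tetradecan-3-one | CCCCCCCCC[C@H](O)CC(=O)CCc1ccc(O)c(OC)c1 | intermediate
7 | (3S)-3-hydroxy-1-(4-hydroxy-3-methoxyphenyl)tetradecan-5-one | CCCCCCCCCC(=O)C[C@@H](O)CCc1ccc(O)c(OC)c1 | intermediate
8 | (3S,5S)-1-(4-hydroxy-3-methoxyphenyl)tetradecane-3,5-diol | CCCCCCCCC[C@H](O)C[C@@H](O)CCc1ccc(O)c(OC)c1 | target

**Totals**
Total step count: 2. Longest linear sequence: 2 steps.

**Steps most likely to fail** (the route has only these two; ranked)

Risk 1 – Step 1. The free-phenol dianion may be poorly soluble, and self-aldol of zingerone or self-condensation of the ester may depress the yield. The fallback sets out from compound 1 and comes back to the route at compound 5, replacing the Claisen by an aldol addition followed by oxidation. Benzylation of 1 (BnBr, K2CO3, acetone, reflux) gives O-benzylzingerone F1. LiN(i-Pr)2 in THF at −78 °C converts it into the kinetic lithium enolate of O-benzylzingerone F2. This adds to commercial decanal to give the lithium aldolate of O-benzyl-[10]-gingerol F3 and, after NH4Cl quench, racemic O-benzyl-[10]-gingerol F4. Dess–Martin periodinane (CH2Cl2, NaHCO3, 0 → 20 °C) oxidises the carbinol to O-benzyl-[10]-gingerdione F5, which erases the racemic centre. Hydrogenolysis (H2 1 atm, Pd on carbon with 10 wt% Pd, EtOAc, 20 °C) removes the benzyl group and delivers 5.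

Risk 2 – Step 2. The second, diastereo-determining reduction may stall or give an unsatisfactory anti:syn ratio on this long-chain phenolic substrate. The fallback sets out from compound 5 and comes back at compound 8, replacing catalyst control at the second centre by substrate-directed hydride delivery. The hydrogenation with RuCl2[(S)-BINAP] is run mildly (H2 about 10 atm, MeOH, 25 °C) and stopped at about one equivalent of H2. The mixture of the (S)-hydroxy ketones 6 and 7 is isolated and reduced with Me4NBH(OAc)3 (MeCN/AcOH 1:1, −30 °C, Evans–Saksena anti reduction). Intramolecular hydride delivery places the new carbinol anti to the existing (S)-carbinol in either regioisomer, so both converge on 8. This detour passes only through listed compounds and makes no new compound (F0).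

**Further compounds**
F1 | step 1 | O-benzylzingerone, 4-[4-(benzyloxy)-3-methoxyphenyl]butan-2-one | CC(=O)CCc1ccc(OCc2ccccc2)c(OC)c1
F2 | step 1 | kinetic lithium enolate of O-benzylzingerone | [Li+].C=C([O-])CCc1ccc(OCc2ccccc2)c(OC)c1
F3 | step 1 | lithium aldolate of O-benzyl-[10]-gingerol (racemic) | [Li+].CCCCCCCCCC([O-])CC(=O)CCc1ccc(OCc2ccccc2)c(OC)c1
F4 | step 1 | racemic O-benzyl-[10]-gingerol, 1-[4-(benzyloxy)-3-methoxyphenyl]-5-hydroxytetradecan-3-one | CCCCCCCCCC(O)CC(=O)CCc1ccc(OCc2ccccc2)c(OC)c1
F5 | step 1 | O-benzyl-[10]-gingerdione, 1-[4-(benzyloxy)-3-methoxyphenyl]tetradecane-3,5-dione | CCCCCCCCCC(=O)CC(=O)CCc1ccc(OCc2ccccc2)c(OC)c1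
F0 | step 2 | none | none
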